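**Plan**
- Retrosynthesis: the phenols are masked as silyl ethers, the ring D–vinyl bond of the stilbene is cut (Heck), C3–O is traced back to C3–acetyl (Baeyer–Villiger), and ring C is opened at O1–C2 and C3–C4.
- Enabling feature: ring D carries a hydroxyl para to the carbon bonded to C4, so C4 can serve as the methide carbon of a ring D para-quinone methide. The C3 oxygen can be replaced for the annulation by an enolisable acetyl group.
- Forward order: rings D and A are joined at C4 by aryllithium addition to an aldehyde, the carbinol is exchanged for a p-tolyl sulfone, and ring C is closed between the ring A phenol, an enone carrying ring B, and the methide. Ring E is attached last.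
- Stereochemistry: C4 is set by a cinchona squaramide in the annulation. C3 (enolisation) and C2 (retro-oxa-Michael) then settle trans and cis to it, respectively, giving the all-equatorial triad. Baeyer–Villiger migration retains C3, and the Heck coupling gives the (E)-alkene.

Key step: step 8

Assumption: one pseudoenantiomer of the squaramide is taken to favour the methide face that leads to (4S); which one is to be established on the first run.

TBS = tert-butyldimethylsilyl; TBSO = tert-butyldimethylsilyloxy.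

Step 1
Reactants: 1 5-bromoresorcinol
Product: 2 2-bromo-4,6-dihydroxybenzaldehyde
Conditions: POCl3, DMF, MeCN, 0 °C → rt; then H2O, 50 °C
Reagents that add atoms: N,N-dimethylformamide CN(C)C=O (formyl carbon); water O (carbonyl oxygen)
Why: Vilsmeier–Haack formylation should occur para to one hydroxyl and ortho to the other, as with resorcinol and orcinol, the site between the two hydroxyls being the more hindered.

Step 2
Reactants: 2 2-bromo-4,6-dihydroxybenzaldehyde
Product: 3 4-(allyloxy)-2-bromo-6-hydroxybenzaldehyde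
Conditions: allyl bromide (1.05 equiv), K2CO3 (1.0 equiv), acetone, rt
Reagents that add atoms: allyl bromide C=CCBr
Why: Williamson etherification is selective for the para hydroxyl because the ortho hydroxyl is hydrogen-bonded to the aldehyde, the usual behaviour of 2,4-dihydroxybenzaldehydes.

Step 3
Reactants: 3 4-(allyloxy)-2-bromo-6-hydroxybenzaldehyde
Product: 4 4-(allyloxy)-2-bromo-6-(TBSO)benzaldehyde
Conditions: TBSCl, imidazole, DMF, rt
Reagents that add atoms: tert-butyldimethylsilyl chloride CC(C)(C)[Si](C)(C)Cl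
Why: Imidazole-mediated silylation of the remaining phenol installs the group that keeps the ring D ortho oxygen from acting as a nucleophile in step 8.

Step 4
Reactants: 5 4-bromoresorcinol
Product: 6 2-bromo-5-(TBSO)phenol
Conditions: TBSCl (1.0 equiv), imidazole, CH2Cl2, −20 → 0 °C
Reagents that add atoms: tert-butyldimethylsilyl chloride CC(C)(C)[Si](C)(C)Cl
Why: Monosilylation with one equivalent of the bulky chloride should favour the hydroxyl remote from bromine on steric grounds, with the minor regioisomer and bis-ether removed by chromatography.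

Step 5
Reactants: 6 2-bromo-5-(TBSO)phenol; 4 4-(allyloxy)-2-bromo-6-(TBSO)benzaldehyde
Product: 8 racemic [4-(allyloxy)-2-bromo-6-(TBSO)phenyl][2-hydroxy-4-(TBSO)phenyl]methanol, via dilithio phenoxide 7 (not isolated)
Conditions: 6 (1.3 equiv), n-BuLi (2.5 equiv), THF, −78 °C; then 4, −78 °C; sat. NH4Cl at −78 °C
Reagents that add atoms: none
Why: Deprotonation followed by bromine–lithium exchange gives the 2-lithiophenoxide, whose 1,2-addition to the aldehyde delivers the ortho-hydroxybenzhydrol with the ring A phenol already free, and the cold quench forestalls silyl migration from the ring D ortho oxygen to the new alkoxide.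

Step 6
Reactants: 8 racemic [4-(allyloxy)-2-bromo-6-(TBSO)phenyl][2-hydroxy-4-(TBSO)phenyl]methanol
Product: 10 racemic 3-bromo-5-(TBSO)-4-{[2-hydroxy-4-(TBSO)phenyl](p-tolylsulfonyl)methyl}phenol, via allyl-protected sulfone 9 (not isolated)
Conditions: p-TolSO2H (3.5 equiv), CH2Cl2, rt; then Pd(PPh3)4 (3 mol%), rt
Reagents that add atoms: p-toluenesulfinic acid Cc1ccc(cc1)S(=O)O
Why: Acid-promoted ionisation of the electron-rich benzhydrol and S-alkylation of sulfinate gives the sulfone, and the same sulfinic acid then acts as allyl scavenger in a Tsuji–Trost deallylation of the aryl allyl ether by zerovalent palladium, conditions that should leave the aryl bromide and the silyl ethers untouched.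

Step 7
Reactants: 11 (E)-4-(4-hydroxyphenyl)but-3-en-2-one
Product: 12 (E)-4-[4-(TBSO)phenyl]but-3-en-2-one
Conditions: TBSCl, imidazole, DMF, rt
Reagents that add atoms: tert-butyldimethylsilyl chloride CC(C)(C)[Si](C)(C)Cl
Why: Standard phenol silylation removes the acidic ring B hydroxyl, which would otherwise compete as a nucleophile in the annulation.

Step 8
Reactants: 10 racemic 3-bromo-5-(TBSO)-4-{[2-hydroxy-4-(TBSO)phenyl](p-tolylsulfonyl)methyl}phenol; 12 (E)-4-[4-(TBSO)phenyl]but-3-en-2-one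
Product: 14 1-[(2S,3S,4S)-4-[2-bromo-4-hydroxy-6-(TBSO)phenyl]-7-(TBSO)-2-[4-(TBSO)phenyl]chroman-3-yl]ethan-1-one, via ring D para-quinone methide 13 (not isolated)
Conditions: 12 (3 equiv), quinine- or quinidine-derived 3,5-bis(trifluoromethyl)phenyl squaramide (10 mol%, pseudoenantiomer giving 14), powdered K2CO3 (2.2 equiv), CH2Cl2, 0 °C → rt
Reagents that add atoms: none
Why: Proposed new method: carbonate-induced loss of p-toluenesulfinate from 10 gives the ring D para-quinone methide 13, the ring A phenoxide adds reversibly to the β-carbon of enone 12 (O1–C2), and the resulting enolate attacks the exocyclic methide carbon (C3–C4), rearomatisation of ring D making the sequence irreversible. The closest known reactions are the organocatalytic oxa-Michael/1,6-addition annulations of isolable ortho-hydroxyphenyl para-quinone methides and the base-mediated release of quinone methides from aryl sulfones; the unhindered methide and the simple enone partner are the untested elements. Ring C closes in a 6-exo-trig mode, the enolate carbon attacking the methide carbon whose double bond lies outside the new ring. C4 is set under catalyst control, the squaramide hydrogen-bonding to the quinone methide carbonyl while the protonated quinuclidine holds the enolate so that one methide face is attacked; C3 then equilibrates by enolisation and C2 by retro-oxa-Michael and re-addition until the acetyl and both aryl groups are equatorial, which is (2S,3S,4S). The step needs enantioface selection at C4 and selection of ring A as the fused ring; the silyl ether on the ortho oxygen of ring D secures the latter by leaving the ring A phenol as the only oxygen that can close a six-membered ring, and slow heterogeneous release of 13 in the presence of excess 12 should limit self-condensation.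

Step 9
Reactants: 14 1-[(2S,3S,4S)-4-[2-bromo-4-hydroxy-6-(TBSO)phenyl]-7-(TBSO)-2-[4-(TBSO)phenyl]chroman-3-yl]ethan-1-one
Product: 15 1-[(2S,3S,4S)-4-[2-bromo-4,6-bis(TBSO)phenyl]-7-(TBSO)-2-[4-(TBSO)phenyl]chroman-3-yl]ethan-1-one
Conditions: TBSCl, imidazole, DMF, rt
Reagents that add atoms: tert-butyldimethylsilyl chloride CC(C)(C)[Si](C)(C)Cl
Why: Silylation of the unhindered ring D para phenol protects it from peracid in the next step, and any base-induced epimerisation at C3 only returns the thermodynamic all-equatorial isomer.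

Step 10
Reactants: 15 1-[(2S,3S,4S)-4-[2-bromo-4,6-bis(TBSO)phenyl]-7-(TBSO)-2-[4-(TBSO)phenyl]chroman-3-yl]ethan-1-one
Product: 16 (2R,3S,4S)-4-[2-bromo-4,6-bis(TBSO)phenyl]-7-(TBSO)-2-[4-(TBSO)phenyl]chroman-3-yl acetate
Conditions: mCPBA (3 equiv), CH2Cl2, 0 °C → rt, dark
Reagents that add atoms: meta-chloroperbenzoic acid OOC(=O)c1cccc(Cl)c1
Why: In the Baeyer–Villiger oxidation the secondary C3 carbon migrates in preference to methyl and with retention, so C3–acetyl becomes C3–OAc without disturbing C2 or C4, and the step is placed before the Heck coupling so that no alkene is exposed to peracid.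

Step 11
Reactants: 17 3,4-dihydroxybenzaldehyde
Product: 18 3,4-bis(TBSO)benzaldehyde
Conditions: TBSCl (2.4 equiv), imidazole, DMF, rt
Reagents that add atoms: tert-butyldimethylsilyl chloride CC(C)(C)[Si](C)(C)Cl
Why: Standard bis-silylation of the catechol gives the same protecting group as on the other phenols, so that one fluoride treatment clears all of them at the end.

Step 12
Reactants: 18 3,4-bis(TBSO)benzaldehyde
Product: 19 3,4-bis(TBSO)styrene
Conditions: Ph3PCH3Br, KN(SiMe3)2, THF, 0 °C → rt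
Reagents that add atoms: methyltriphenylphosphonium bromide C[P+](c1ccccc1)(c1ccccc1)c1ccccc1.[Br-]
Why: Wittig methylenation of an aromatic aldehyde with the non-stabilised ylide is reliable and tolerates aryl silyl ethers.

Step 13
Reactants: 16 (2R,3S,4S)-4-[2-bromo-4,6-bis(TBSO)phenyl]-7-(TBSO)-2-[4-(TBSO)phenyl]chroman-3-yl acetate; 19 3,4-bis(TBSO)styrene
Product: 20 (2R,3S,4S)-4-{2-[(E)-2-[3,4-bis(TBSO)phenyl]ethenyl]-4,6-bis(TBSO)phenyl}-7-(TBSO)-2-[4-(TBSO)phenyl]chroman-3-yl acetate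
Conditions: 19 (1.5 equiv), Pd2(dba)3 (2.5 mol%), [(t-Bu)3PH]BF4 (10 mol%), Cy2NMe, 1,4-dioxane, 80 °C
Reagents that add atoms: none
Why: In this Mizoroki–Heck coupling the bulky electron-rich phosphine should permit oxidative addition at the ortho-substituted bromide at moderate temperature, and syn insertion followed by syn β-hydride elimination gives the (E)-stilbene, the acetate keeping the C3 oxygen from intercepting the arylpalladium intermediate.

Step 14
Reactants: 20 (2R,3S,4S)-4-{2-[(E)-2-[3,4-bis(TBSO)phenyl]ethenyl]-4,6-bis(TBSO)phenyl}-7-(TBSO)-2-[4-(TBSO)phenyl]chroman-3-yl acetate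
Product: 21 (2R,3S,4S)-4-{2-[(E)-2-[3,4-bis(TBSO)phenyl]ethenyl]-4,6-bis(TBSO)phenyl}-7-(TBSO)-2-[4-(TBSO)phenyl]chroman-3-ol
Conditions: i-Bu2AlH (3 equiv), CH2Cl2, −78 °C; aq. potassium sodium tartrate
Reagents that add atoms: none
Why: Reductive cleavage of the acetate by the aluminium hydride at low temperature spares the aryl silyl ethers and the stilbene, whereas basic methanolysis would cleave the silyl ethers unevenly.

Step 15
Reactants: 21 (2R,3S,4S)-4-{2-[(E)-2-[3,4-bis(TBSO)phenyl]ethenyl]-4,6-bis(TBSO)phenyl}-7-(TBSO)-2-[4-(TBSO)phenyl]chroman-3-ol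
Product: 22 (2R,3S,4S)-4-{2-[(E)-2-(3,4-dihydroxyphenyl)ethenyl]-4,6-dihydroxyphenyl}-2-(4-hydroxyphenyl)chroman-3,7-diol (CNP0170061.1)
Conditions: Bu4NF (8 equiv), AcOH (8 equiv), THF, 0 °C → rt, argon
Reagents that add atoms: none
Why: Fluoride desilylation buffered with acetic acid removes all six aryl silyl ethers while keeping the polyphenol protonated, which should avoid catechol oxidation and base-induced opening of ring C at C2.

**Compound list**
1 | 5-bromoresorcinol | Oc1cc(O)cc(Br)c1 | starting material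
2 | 2-bromo-4,6-dihydroxybenzaldehyde | O=Cc1c(O)cc(O)cc1Br | intermediate
3 | 4-(allyloxy)-2-bromo-6-hydroxybenzaldehyde | O=Cc1c(O)cc(OCC=C)cc1Br | intermediate
4 | 4-(allyloxy)-2-bromo-6-(TBSO)benzaldehyde | O=Cc1c(O[Si](C)(C)C(C)(C)C)cc(OCC=C)cc1Br | intermediate
5 | 4-bromoresorcinol | Oc1ccc(Br)c(O)c1 | starting material
6 | 2-bromo-5-(TBSO)phenol | Oc1cc(O[Si](C)(C)C(C)(C)C)ccc1Br | intermediate
7 | lithium 2-lithio-5-(TBSO)phenoxide (not isolated) | [Li]Oc1cc(O[Si](C)(C)C(C)(C)C)ccc1[Li] | intermediate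
8 | racemic [4-(allyloxy)-2-bromo-6-(TBSO)phenyl][2-hydroxy-4-(TBSO)phenyl]methanol | OC(c1ccc(O[Si](C)(C)C(C)(C)C)cc1O)c1c(Br)cc(OCC=C)cc1O[Si](C)(C)C(C)(C)C | intermediate
9 | racemic 2-{[4-(allyloxy)-2-bromo-6-(TBSO)phenyl](p-tolylsulfonyl)methyl}-5-(TBSO)phenol (not isolated) | Cc1ccc(cc1)S(=O)(=O)C(c1ccc(O[Si](C)(C)C(C)(C)C)cc1O)c1c(Br)cc(OCC=C)cc1O[Si](C)(C)C(C)(C)C | intermediate
10 | racemic 3-bromo-5-(TBSO)-4-{[2-hydroxy-4-(TBSO)phenyl](p-tolylsulfonyl)methyl}phenol (key-step precursor) | Cc1ccc(cc1)S(=O)(=O)C(c1ccc(O[Si](C)(C)C(C)(C)C)cc1O)c1c(Br)cc(O)cc1O[Si](C)(C)C(C)(C)C | intermediate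
11 | (E)-4-(4-hydroxyphenyl)but-3-en-2-one | CC(=O)/C=C/c1ccc(O)cc1 | starting material
12 | (E)-4-[4-(TBSO)phenyl]but-3-en-2-one (key-step precursor) | CC(=O)/C=C/c1ccc(O[Si](C)(C)C(C)(C)C)cc1 | intermediate
13 | 3-bromo-5-(TBSO)-4-{[2-hydroxy-4-(TBSO)phenyl]methylidene}cyclohexa-2,5-dien-1-one, alkene geometry not defined (not isolated) | O=C1C=C(Br)C(=Cc2ccc(O[Si](C)(C)C(C)(C)C)cc2O)C(O[Si](C)(C)C(C)(C)C)=C1 | intermediate
14 | 1-[(2S,3S,4S)-4-[2-bromo-4-hydroxy-6-(TBSO)phenyl]-7-(TBSO)-2-[4-(TBSO)phenyl]chroman-3-yl]ethan-1-one (key-step product) | CC(C)(C)[Si](C)(C)Oc1ccc([C@H]2Oc3cc(O[Si](C)(C)C(C)(C)C)ccc3[C@@H](c3c(O[Si](C)(C)C(C)(C)C)cc(O)cc3Br)[C@@H]2C(C)=O)cc1 | intermediate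
15 | 1-[(2S,3S,4S)-4-[2-bromo-4,6-bis(TBSO)phenyl]-7-(TBSO)-2-[4-(TBSO)phenyl]chroman-3-yl]ethan-1-one | CC(C)(C)[Si](C)(C)Oc1ccc([C@H]2Oc3cc(O[Si](C)(C)C(C)(C)C)ccc3[C@@H](c3c(O[Si](C)(C)C(C)(C)C)cc(O[Si](C)(C)C(C)(C)C)cc3Br)[C@@H]2C(C)=O)cc1 | intermediate
16 | (2R,3S,4S)-4-[2-bromo-4,6-bis(TBSO)phenyl]-7-(TBSO)-2-[4-(TBSO)phenyl]chroman-3-yl acetate | CC(C)(C)[Si](C)(C)Oc1ccc([C@H]2Oc3cc(O[Si](C)(C)C(C)(C)C)ccc3[C@@H](c3c(O[Si](C)(C)C(C)(C)C)cc(O[Si](C)(C)C(C)(C)C)cc3Br)[C@@H]2OC(C)=O)cc1 | intermediate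
17 | 3,4-dihydroxybenzaldehyde | O=Cc1ccc(O)c(O)c1 | starting material
18 | 3,4-bis(TBSO)benzaldehyde | O=Cc1ccc(O[Si](C)(C)C(C)(C)C)c(O[Si](C)(C)C(C)(C)C)c1 | intermediate
19 | 3,4-bis(TBSO)styrene | C=Cc1ccc(O[Si](C)(C)C(C)(C)C)c(O[Si](C)(C)C(C)(C)C)c1 | intermediate
20 | (2R,3S,4S)-4-{2-[(E)-2-[3,4-bis(TBSO)phenyl]ethenyl]-4,6-bis(TBSO)phenyl}-7-(TBSO)-2-[4-(TBSO)phenyl]chroman-3-yl acetate | CC(C)(C)[Si](C)(C)Oc1ccc([C@H]2Oc3cc(O[Si](C)(C)C(C)(C)C)ccc3[C@@H](c3c(O[Si](C)(C)C(C)(C)C)cc(O[Si](C)(C)C(C)(C)C)cc3/C=C/c3ccc(O[Si](C)(C)C(C)(C)C)c(O[Si](C)(C)C(C)(C)C)c3)[C@@H]2OC(C)=O)cc1 | intermediate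
21 | (2R,3S,4S)-4-{2-[(E)-2-[3,4-bis(TBSO)phenyl]ethenyl]-4,6-bis(TBSO)phenyl}-7-(TBSO)-2-[4-(TBSO)phenyl]chroman-3-ol | CC(C)(C)[Si](C)(C)Oc1ccc([C@H]2Oc3cc(O[Si](C)(C)C(C)(C)C)ccc3[C@@H](c3c(O[Si](C)(C)C(C)(C)C)cc(O[Si](C)(C)C(C)(C)C)cc3/C=C/c3ccc(O[Si](C)(C)C(C)(C)C)c(O[Si](C)(C)C(C)(C)C)c3)[C@@H]2O)cc1 | intermediate
22 | (2R,3S,4S)-4-{2-[(E)-2-(3,4-dihydroxyphenyl)ethenyl]-4,6-dihydroxyphenyl}-2-(4-hydroxyphenyl)chroman-3,7-diol | Oc1ccc([C@H]2Oc3cc(O)ccc3[C@@H](c3c(O)cc(O)cc3/C=C/c3ccc(O)c(O)c3)[C@@H]2O)cc1 | target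

**Step count**
Total steps: 15. Longest linear sequence: 11 steps (1, 2, 3, 5, 6, 8, 9, 10, 13, 14, 15).

**Steps most likely to fail**

Step 8. The unhindered quinone methide may condense with itself faster than the enolate can be intercepted, the oxa-Michael equilibrium with the electron-rich enone may lie too far back, or facial selection at C4 may be poor. The fallback uses known chemistry, sets out from aldehyde 2 and bromophenol 6, and returns at acetate 16.
- Aldehyde 2 would be bis-silylated (TBSCl, imidazole) to 2-bromo-4,6-bis(TBSO)benzaldehyde F1.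
- F1 would be combined with the dilithio phenoxide 7 from 6, as in step 5, to give the carbinol racemic [2-bromo-4,6-bis(TBSO)phenyl][2-hydroxy-4-(TBSO)phenyl]methanol F2.
- A BINOL-derived chiral phosphoric acid (enantiomer chosen for the 4S series) would dehydrate F2 to the ring A ortho-quinone methide and mediate its enantioselective trapping by the enamide N-{1-[4-(TBSO)phenyl]ethenyl}acetamide F3. F3 would be made in one pot from commercial 4-(TBSO)benzonitrile with MeMgBr and then Ac2O.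
- The trapping gives the 2-acetamidochroman F4, which on treatment with catalytic TsOH loses acetamide to give the (4S)-2,4-diaryl-4H-chromene F5.
- Hydroboration (BH3·SMe2) anti to the C4 aryl group and oxidation (NaBO3·4H2O) would give the all-trans flavan-3-ol (2R,3S,4S)-4-[2-bromo-4,6-bis(TBSO)phenyl]-7-(TBSO)-2-[4-(TBSO)phenyl]chroman-3-ol F6.
- Acetylation (Ac2O, pyridine, DMAP) returns the route at 16.

Step 10. Peracid may attack the electron-rich silyloxyarenes, or addition to the hindered carbonyl flanked by two aryl-bearing carbons may be too slow. The fallback sets out from ketone 15 and returns at acetate 16.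
- Kinetic enolisation toward the methyl group (LiN(i-Pr)2, Me3SiCl, THF, −78 °C) would give the trimethylsilyl enol ether F7.
- Ozonolysis (O3, CH2Cl2, −78 °C; Me2S) would cleave it to the (2S,3S,4S)-chroman-3-carboxylic acid F8.
- Coupling with N-hydroxypyridine-2-thione (DCC) gives the Barton ester F9.
- Photolysis under O2 with t-BuSH (Barton decarboxylative hydroxylation) should trap the C3 radical on the face opposite both aryl groups as the hydroperoxide F10.
- P(OMe)3 reduces F10 to the flavan-3-ol F6 described above, and acetylation (Ac2O, pyridine, DMAP) gives 16.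

Step 13. Oxidative addition and alkene insertion at the bromide crowded by the C4 substituent may be slow, allowing hydrodebromination and catalyst decomposition. The fallback sets out from aldehyde 18 and returns at stilbene 20.
- Takai–Utimoto-type olefination of 18 with Cl2CHBpin, CrCl2 and LiI in THF would give the (E)-alkenyl pinacol boronate 2-{(E)-2-[3,4-bis(TBSO)phenyl]ethenyl}-4,4,5,5-tetramethyl-1,3,2-dioxaborolane F11.
- Suzuki–Miyaura coupling of F11 with bromide 16 (Pd(OAc)2, SPhos, K3PO4, THF/H2O, 40 °C) brings in the alkene preformed and gives 20.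

Further compounds
F1 | step 8 | 2-bromo-4,6-bis(TBSO)benzaldehyde | O=Cc1c(O[Si](C)(C)C(C)(C)C)cc(O[Si](C)(C)C(C)(C)C)cc1Br
F2 | step 8 | racemic [2-bromo-4,6-bis(TBSO)phenyl][2-hydroxy-4-(TBSO)phenyl]methanol | OC(c1ccc(O[Si](C)(C)C(C)(C)C)cc1O)c1c(Br)cc(O[Si](C)(C)C(C)(C)C)cc1O[Si](C)(C)C(C)(C)C
F3 | step 8 | N-{1-[4-(TBSO)phenyl]ethenyl}acetamide | CC(=O)NC(=C)c1ccc(O[Si](C)(C)C(C)(C)C)cc1
F4 | step 8 | N-{(4S)-4-[2-bromo-4,6-bis(TBSO)phenyl]-7-(TBSO)-2-[4-(TBSO)phenyl]chroman-2-yl}acetamide, C2 configuration not defined | CC(=O)NC1(c2ccc(O[Si](C)(C)C(C)(C)C)cc2)C[C@H](c2c(O[Si](C)(C)C(C)(C)C)cc(O[Si](C)(C)C(C)(C)C)cc2Br)c2ccc(O[Si](C)(C)C(C)(C)C)cc2O1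
F5 | step 8 | (4S)-4-[2-bromo-4,6-bis(TBSO)phenyl]-7-(TBSO)-2-[4-(TBSO)phenyl]-4H-chromene | CC(C)(C)[Si](C)(C)Oc1ccc(C2=C[C@H](c3c(O[Si](C)(C)C(C)(C)C)cc(O[Si](C)(C)C(C)(C)C)cc3Br)c3ccc(O[Si](C)(C)C(C)(C)C)cc3O2)cc1
F6 | step 8 | (2R,3S,4S)-4-[2-bromo-4,6-bis(TBSO)phenyl]-7-(TBSO)-2-[4-(TBSO)phenyl]chroman-3-ol | CC(C)(C)[Si](C)(C)Oc1ccc([C@H]2Oc3cc(O[Si](C)(C)C(C)(C)C)ccc3[C@@H](c3c(O[Si](C)(C)C(C)(C)C)cc(O[Si](C)(C)C(C)(C)C)cc3Br)[C@@H]2O)cc1
F7 | step 10 | (2S,3S,4S)-4-[2-bromo-4,6-bis(TBSO)phenyl]-7-(TBSO)-2-[4-(TBSO)phenyl]-3-[1-(trimethylsilyloxy)ethenyl]chroman | CC(C)(C)[Si](C)(C)Oc1ccc([C@H]2Oc3cc(O[Si](C)(C)C(C)(C)C)ccc3[C@@H](c3c(O[Si](C)(C)C(C)(C)C)cc(O[Si](C)(C)C(C)(C)C)cc3Br)[C@@H]2C(=C)O[Si](C)(C)C)cc1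
F8 | step 10 | (2S,3S,4S)-4-[2-bromo-4,6-bis(TBSO)phenyl]-7-(TBSO)-2-[4-(TBSO)phenyl]chroman-3-carboxylic acid | CC(C)(C)[Si](C)(C)Oc1ccc([C@H]2Oc3cc(O[Si](C)(C)C(C)(C)C)ccc3[C@@H](c3c(O[Si](C)(C)C(C)(C)C)cc(O[Si](C)(C)C(C)(C)C)cc3Br)[C@@H]2C(=O)O)cc1
F9 | step 10 | 2-thioxopyridin-1(2H)-yl (2S,3S,4S)-4-[2-bromo-4,6-bis(TBSO)phenyl]-7-(TBSO)-2-[4-(TBSO)phenyl]chroman-3-carboxylate | CC(C)(C)[Si](C)(C)Oc1ccc([C@H]2Oc3cc(O[Si](C)(C)C(C)(C)C)ccc3[C@@H](c3c(O[Si](C)(C)C(C)(C)C)cc(O[Si](C)(C)C(C)(C)C)cc3Br)[C@@H]2C(=O)ON4C=CC=CC4=S)cc1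
F10 | step 10 | (2R,3S,4S)-4-[2-bromo-4,6-bis(TBSO)phenyl]-3-hydroperoxy-7-(TBSO)-2-[4-(TBSO)phenyl]chroman | CC(C)(C)[Si](C)(C)Oc1ccc([C@H]2Oc3cc(O[Si](C)(C)C(C)(C)C)ccc3[C@@H](c3c(O[Si](C)(C)C(C)(C)C)cc(O[Si](C)(C)C(C)(C)C)cc3Br)[C@@H]2OO)cc1
F11 | step 13 | 2-{(E)-2-[3,4-bis(TBSO)phenyl]ethenyl}-4,4,5,5-tetramethyl-1,3,2-dioxaborolane | CC1(C)OB(/C=C/c2ccc(O[Si](C)(C)C(C)(C)C)c(O[Si](C)(C)C(C)(C)C)c2)OC1(C)C
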